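**Retrosynthetic overview**

- Target 25 ⇐ hydroquinone 23 (desilylation, oxidation) ⇐ cyclobutenone 20 by thermal four-to-six ring expansion. The benzoquinone ring is the only ring of the target and is formed last (step 13), from the four-membered squarate ring.
- Enabling feature (quinone numbering: C1 and C4 carbonyl carbons, C2 OCH3, C3 OH, C5 CH3, C6 hexaprenyl): C1(=O)–C2(OCH3)=C3(OH)–C4(=O) is a contiguous, fully oxygenated four-carbon arc with its two C–O termini para, that is, a latent squaric acid ring. C5(CH3)=C6(CH2R) is a two-carbon alkene that can sit as an alkenyl group on C4 of a cyclobutenone.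
- 20 ⇐ squarate 18 + alkenyllithium 19 (from stannane 15). OCH3 is kept and OH is carried as OSi(i-Pr)3, which is also meant to steer the addition.
- 15 ⇐ hexaprenyl bromide 11 + stannylpropyne 12 (hydrozirconation, alkenyl–allyl coupling); 11 ⇐ two farnesyl units 1 and 3 (sulfone alkylation, desulfonylation).

Key step: step 13

Remark: 1, 3, 12 and 16 are taken as commercial; the racemic centres formed in 8 and 20 are removed in steps 6 and 13, so only alkene geometry has to be carried through.
Abbreviation in names: "all-E-hexaprenyl" = (2E,6E,10E,14E,18E)-3,7,11,15,19,23-hexamethyltetracosa-2,6,10,14,18,22-hexaen-1-yl.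

**Route**

Step 1
Reactants: 1 (2E,6E)-farnesyl bromide
Product: 2 (2E,6E)-farnesyl p-tolyl sulfone
Conditions: NaSO2C6H4CH3 (sodium p-toluenesulfinate), DMF, rt
Reagents that add atoms: sodium p-toluenesulfinate, [Na+].[O-]S(=O)c1ccc(C)cc1
Why: SN2 S-alkylation of the sulfinate by the primary allylic bromide (allylic sulfone synthesis) should proceed without allylic transposition and leave both E alkenes untouched.

Step 2
Reactants: 3 (2E,6E)-farnesol
Product: 4 (2E,6E)-farnesyl tert-butyldimethylsilyl ether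
Conditions: TBSCl, imidazole, DMF, rt
Reagents that add atoms: tert-butyldimethylsilyl chloride, CC(C)(C)[Si](C)(C)Cl
Why: Standard silyl ether formation protects the allylic alcohol against the oxidation, bromination and organolithium steps that follow.

Step 3
Reactants: 4 (2E,6E)-farnesyl tert-butyldimethylsilyl ether
Product: 5 (2E,6E,10E)-12-[(tert-butyldimethylsilyl)oxy]-2,6,10-trimethyldodeca-2,6,10-trien-1-ol
Conditions: SeO2 (cat.), t-BuOOH, salicylic acid (cat.), CH2Cl2, 0 °C to rt
Reagents that add atoms: tert-butyl hydroperoxide (oxygen atom, passed on through catalytic SeO2), CC(C)(C)OO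
Why: SeO2-catalysed allylic oxidation (Riley oxidation, ene reaction then [2,3]-sigmatropic shift) should hydroxylate the E-methyl group of the terminal, most electron-rich trisubstituted alkene, the ordered sigmatropic step fixing the 10E geometry, while the C2 alkene is deactivated by the allylic silyloxy group.

Step 4
Reactants: 5 (2E,6E,10E)-12-[(tert-butyldimethylsilyl)oxy]-2,6,10-trimethyldodeca-2,6,10-trien-1-ol
Product: 6 tert-butyl{[(2E,6E,10E)-12-bromo-3,7,11-trimethyldodeca-2,6,10-trien-1-yl]oxy}dimethylsilane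
Conditions: CBr4, PPh3, CH2Cl2, –20 °C
Reagents that add atoms: carbon tetrabromide, BrC(Br)(Br)Br
Why: Appel bromination of the primary allylic alcohol at low temperature should give the bromide with retention of the E geometry.

Step 5
Reactants: 2 (2E,6E)-farnesyl p-tolyl sulfone; 6 tert-butyl{[(2E,6E,10E)-12-bromo-3,7,11-trimethyldodeca-2,6,10-trien-1-yl]oxy}dimethylsilane
Product: 8 tert-butyldimethylsilyl ether of (2E,6E,10E,14E,18E)-3,7,11,15,19,23-hexamethyl-13-(p-tolylsulfonyl)tetracosa-2,6,10,14,18,22-hexaen-1-ol (racemic at C13), via lithiated sulfone 7 (not isolated)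
Conditions: n-BuLi, THF, –78 °C; then 6, THF/DMPU, –78 °C
Reagents that add atoms: none
Why: α-Lithiation of the allylic sulfone and SN2 alkylation by the allylic bromide (sulfone-based head-to-tail prenyl coupling) joins the two C15 units at the carbon α to sulfur; the new sulfone-bearing centre is racemic and disappears in step 6.

Step 6
Reactants: 8 C30 sulfone silyl ether
Product: 9 all-E-hexaprenyl tert-butyldimethylsilyl ether
Conditions: LiBHEt3, PdCl2(dppp) (5 mol %), THF, 0 °C
Reagents that add atoms: none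
Why: Palladium-catalysed reductive desulfonylation of the allylic sulfone proceeds through a π-allylpalladium hydride that delivers hydrogen to the less substituted terminus, so the alkene should stay in place with E geometry.

Step 7
Reactants: 9 all-E-hexaprenyl tert-butyldimethylsilyl ether
Product: 10 all-E-hexaprenol
Conditions: TBAF, THF, rt
Reagents that add atoms: none
Why: Fluoride cleavage of the silyl ether is selective and harmless to the polyene.

Step 8
Reactants: 10 all-E-hexaprenol
Product: 11 all-E-hexaprenyl bromide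
Conditions: PBr3, Et2O, –10 °C
Reagents that add atoms: phosphorus tribromide, BrP(Br)Br
Why: PBr3 converts the primary allylic alcohol into the bromide by SN2 at low temperature without E/Z erosion.

Step 9
Reactants: 12 tributyl(prop-1-yn-1-yl)stannane; 11 all-E-hexaprenyl bromide
Product: 15 tributyl[(2Z,5E,9E,13E,17E,21E)-6,10,14,18,22,26-hexamethylheptacosa-2,5,9,13,17,21,25-heptaen-3-yl]stannane, via alkenylzirconocene 13 (not isolated), via alkenylzinc chloride 14 (not isolated)
Conditions: Cp2Zr(H)Cl, THF, rt; then ZnCl2, Pd(PPh3)4 (5 mol %), 11, THF, 0 °C to rt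
Reagents that add atoms: none
Why: syn-Hydrozirconation of the alkynylstannane places zirconium on the tin-bearing carbon (cis to H), and after transmetalation to zinc a Negishi alkenyl–allyl coupling under zerovalent palladium should join that carbon to the primary terminus of the allyl unit with retention of both alkene geometries, the C–Sn bond being much slower to transmetalate.

Step 10
Reactants: 16 dimethyl squarate
Product: 17 sodium 2-methoxy-3,4-dioxocyclobut-1-en-1-olate
Conditions: NaOH (1.0 equiv), MeOH, 0 °C to rt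
Reagents that add atoms: sodium hydroxide, [Na+].[OH-]
Why: Addition–elimination of hydroxide at one vinylogous ester carbon (mono-saponification) should stop cleanly because the resulting squarate monoanion is no longer electrophilic.

Step 11
Reactants: 17 sodium 2-methoxy-3,4-dioxocyclobut-1-en-1-olate
Product: 18 3-methoxy-4-[(triisopropylsilyl)oxy]cyclobut-3-ene-1,2-dione
Conditions: i-Pr3SiOTf, MeCN/CH2Cl2, 0 °C; filtration, used without chromatography
Reagents that add atoms: triisopropylsilyl trifluoromethanesulfonate, CC(C)[Si](OS(=O)(=O)C(F)(F)F)(C(C)C)C(C)C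
Why: O-Silylation of the oxyanion (silyl ester formation) can give only one product because the two oxygens of the 1,3-dioxo anion are equivalent.

Step 12
Reactants: 15 alkenylstannane; 18 3-methoxy-4-[(triisopropylsilyl)oxy]cyclobut-3-ene-1,2-dione
Product: 20 4-hydroxy-3-methoxy-4-[(2Z,5E,9E,13E,17E,21E)-6,10,14,18,22,26-hexamethylheptacosa-2,5,9,13,17,21,25-heptaen-3-yl]-2-[(triisopropylsilyl)oxy]cyclobut-2-en-1-one (racemic), via alkenyllithium 19 (not isolated)
Conditions: n-BuLi, THF, –78 to –50 °C; then 18, –78 °C; NH4Cl (aq)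
Reagents that add atoms: none
Why: Tin–lithium exchange proceeds with retention to alkenyllithium 19, whose 1,2-addition to a squarate carbonyl (organolithium addition to a squaric ester) should take place at the carbonyl flanked by the methoxy-bearing carbon, because the other carbonyl is shielded by the adjacent triisopropylsilyloxy group, which unlike methoxy is also too weak a Lewis base to help bind lithium; the carbinol centre forms racemic and is destroyed in step 13.

Step 13
Reactants: 20 alkenyl hydroxycyclobutenone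
Product: 23 3-methoxy-6-methyl-5-(all-E-hexaprenyl)-2-[(triisopropylsilyl)oxy]benzene-1,4-diol, via dienylketene 21 (not isolated), via cyclohexadienone 22 (not isolated)
Conditions: PhMe (0.02 M), 110 °C, argon; crude product taken on directly
Reagents that add atoms: none
Why: At 110 °C the cyclobutenone should undergo conrotatory 4π-electrocyclic opening of the C1–C4 bond, the C4 hydroxyl rotating outward as donor substituents do, which puts the alkenyl group cis to the ketene arm in dienylketene 21. The ketene carbon then bonds to the CH(CH3) terminus of the alkenyl group in a disrotatory 6π-electrocyclisation (the only ring closure of the step, six-membered and all-carbon) to give cyclohexa-2,4-dienone 22, whose single sp3 centre (C6, racemic, no control needed) is erased at once by enolisation to the aromatic hydroquinone 23. The closest known reaction type is the thermal ring expansion of squarate-derived 4-alkenyl-4-hydroxycyclobutenones to hydroquinones (Moore rearrangement). The selectivity required is torquoselectivity (hydroxyl outward, otherwise the ketene is trapped by OH as a furanone), secured by the oxygen lone pair, and 6π closure ahead of a 1,7-hydrogen shift from the cis methyl group, favoured by the unhindered sp-hybridised ketene terminus and the gain of aromaticity. Regiochemistry is not at risk in this step, because ring connectivity alone fixes that cyclobutenone C1 and C4 become the para C–O carbons, C2 and C3 keep OSi(i-Pr)3 and OCH3, and the alkenyl carbons deliver CH2R next to old C4 and CH3 next to old C1.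

Step 14
Reactants: 23 silyl-protected hydroquinone
Product: 25 3-demethylubiquinone-6, via benzenetriol 24 (not isolated)
Conditions: HF·pyridine, pyridine, THF, 0 °C; then Ag2O, Et2O, rt
Reagents that add atoms: none
Why: Fluoride removes the aryl silyl ether, and Ag2O oxidises the para-dihydroxy pair of triol 24 to the quinone (hydroquinone oxidation), the third hydroxyl remaining as the vinylogous-acid OH of the target.

**Compound list**

1 | (2E,6E)-farnesyl bromide | BrC/C=C(\C)CC/C=C(\C)CCC=C(C)C | starting material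
2 | (2E,6E)-farnesyl p-tolyl sulfone | Cc1ccc(cc1)S(=O)(=O)C/C=C(\C)CC/C=C(\C)CCC=C(C)C | intermediate
3 | (2E,6E)-farnesol | OC/C=C(\C)CC/C=C(\C)CCC=C(C)C | starting material
4 | (2E,6E)-farnesyl tert-butyldimethylsilyl ether | CC(C)(C)[Si](C)(C)OC/C=C(\C)CC/C=C(\C)CCC=C(C)C | intermediate
5 | (2E,6E,10E)-12-[(tert-butyldimethylsilyl)oxy]-2,6,10-trimethyldodeca-2,6,10-trien-1-ol | CC(C)(C)[Si](C)(C)OC/C=C(\C)CC/C=C(\C)CC/C=C(\C)CO | intermediate
6 | tert-butyl{[(2E,6E,10E)-12-bromo-3,7,11-trimethyldodeca-2,6,10-trien-1-yl]oxy}dimethylsilane | CC(C)(C)[Si](C)(C)OC/C=C(\C)CC/C=C(\C)CC/C=C(\C)CBr | intermediate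
7 | α-lithio (2E,6E)-farnesyl p-tolyl sulfone | Cc1ccc(cc1)S(=O)(=O)C([Li])/C=C(\C)CC/C=C(\C)CCC=C(C)C | intermediate
8 | tert-butyldimethylsilyl ether of (2E,6E,10E,14E,18E)-3,7,11,15,19,23-hexamethyl-13-(p-tolylsulfonyl)tetracosa-2,6,10,14,18,22-hexaen-1-ol, racemic at C13 | CC(C)(C)[Si](C)(C)OC/C=C(\C)CC/C=C(\C)CC/C=C(\C)CC(S(=O)(=O)c1ccc(C)cc1)/C=C(\C)CC/C=C(\C)CCC=C(C)C | intermediate
9 | all-E-hexaprenyl tert-butyldimethylsilyl ether | CC(C)(C)[Si](C)(C)OC/C=C(\C)CC/C=C(\C)CC/C=C(\C)CC/C=C(\C)CC/C=C(\C)CCC=C(C)C | intermediate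
10 | all-E-hexaprenol | OC/C=C(\C)CC/C=C(\C)CC/C=C(\C)CC/C=C(\C)CC/C=C(\C)CCC=C(C)C | intermediate
11 | all-E-hexaprenyl bromide | BrC/C=C(\C)CC/C=C(\C)CC/C=C(\C)CC/C=C(\C)CC/C=C(\C)CCC=C(C)C | intermediate
12 | tributyl(prop-1-yn-1-yl)stannane | CC#C[Sn](CCCC)(CCCC)CCCC | starting material
13 | chlorobis(cyclopentadienyl)[(Z)-1-(tributylstannyl)prop-1-en-1-yl]zirconium | C/C=C(\[Sn](CCCC)(CCCC)CCCC)[Zr](Cl)(C1C=CC=C1)C1C=CC=C1 | intermediate
14 | chloro[(Z)-1-(tributylstannyl)prop-1-en-1-yl]zinc | C/C=C(\[Sn](CCCC)(CCCC)CCCC)[Zn]Cl | intermediate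
15 | tributyl[(2Z,5E,9E,13E,17E,21E)-6,10,14,18,22,26-hexamethylheptacosa-2,5,9,13,17,21,25-heptaen-3-yl]stannane | C/C=C(\[Sn](CCCC)(CCCC)CCCC)C/C=C(\C)CC/C=C(\C)CC/C=C(\C)CC/C=C(\C)CC/C=C(\C)CCC=C(C)C | intermediate
16 | dimethyl squarate (3,4-dimethoxycyclobut-3-ene-1,2-dione) | COC1=C(OC)C(=O)C1=O | starting material
17 | sodium 2-methoxy-3,4-dioxocyclobut-1-en-1-olate | COC1=C([O-])C(=O)C1=O.[Na+] | intermediate
18 | 3-methoxy-4-[(triisopropylsilyl)oxy]cyclobut-3-ene-1,2-dione | COC1=C(O[Si](C(C)C)(C(C)C)C(C)C)C(=O)C1=O | intermediate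
19 | [(2E,5E,9E,13E,17E,21E)-6,10,14,18,22,26-hexamethylheptacosa-2,5,9,13,17,21,25-heptaen-3-yl]lithium | C/C=C(\[Li])C/C=C(\C)CC/C=C(\C)CC/C=C(\C)CC/C=C(\C)CC/C=C(\C)CCC=C(C)C | intermediate
20 | 4-hydroxy-3-methoxy-4-[(2Z,5E,9E,13E,17E,21E)-6,10,14,18,22,26-hexamethylheptacosa-2,5,9,13,17,21,25-heptaen-3-yl]-2-[(triisopropylsilyl)oxy]cyclobut-2-en-1-one, racemic | C/C=C(\C1(O)C(=O)C(O[Si](C(C)C)(C(C)C)C(C)C)=C1OC)C/C=C(\C)CC/C=C(\C)CC/C=C(\C)CC/C=C(\C)CC/C=C(\C)CCC=C(C)C | intermediate
21 | (3Z,5Z)-4-hydroxy-3-methoxy-5-(all-E-hexaprenyl)-2-[(triisopropylsilyl)oxy]hepta-1,3,5-trien-1-one (dienylketene) | O=C=C(O[Si](C(C)C)(C(C)C)C(C)C)/C(OC)=C(/O)\C(C/C=C(\C)CC/C=C(\C)CC/C=C(\C)CC/C=C(\C)CC/C=C(\C)CCC=C(C)C)=C/C | intermediate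
22 | 4-hydroxy-3-methoxy-6-methyl-5-(all-E-hexaprenyl)-2-[(triisopropylsilyl)oxy]cyclohexa-2,4-dien-1-one, racemic at C6 | CC1C(=O)C(O[Si](C(C)C)(C(C)C)C(C)C)=C(OC)C(O)=C1C/C=C(\C)CC/C=C(\C)CC/C=C(\C)CC/C=C(\C)CC/C=C(\C)CCC=C(C)C | intermediate
23 | 3-methoxy-6-methyl-5-(all-E-hexaprenyl)-2-[(triisopropylsilyl)oxy]benzene-1,4-diol | Cc1c(O)c(O[Si](C(C)C)(C(C)C)C(C)C)c(OC)c(O)c1C/C=C(\C)CC/C=C(\C)CC/C=C(\C)CC/C=C(\C)CC/C=C(\C)CCC=C(C)C | intermediate
24 | 3-methoxy-6-methyl-5-(all-E-hexaprenyl)benzene-1,2,4-triol | Cc1c(O)c(O)c(OC)c(O)c1C/C=C(\C)CC/C=C(\C)CC/C=C(\C)CC/C=C(\C)CC/C=C(\C)CCC=C(C)C | intermediate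
25 | 3-demethylubiquinone-6 (3-hydroxy-2-methoxy-5-methyl-6-(all-E-hexaprenyl)-1,4-benzoquinone) | COC1=C(O)C(=O)C(C)=C(C/C=C(\C)CC/C=C(\C)CC/C=C(\C)CC/C=C(\C)CC/C=C(\C)CCC=C(C)C)C1=O | target

**Step count**

Total steps: 14. Longest linear sequence: 11 steps (steps 2–9 and 12–14, from farnesol 3).

**Steps most likely to fail**

Step 12 (highest risk). The alkenyllithium may not discriminate well enough between the two squarate carbonyls, or may attack silicon. Addition at the carbonyl next to the silyloxy carbon, followed by silyl migration to the new alkoxide, would lead on to the isomer with OH and OCH3 exchanged. Fallback (oxygen differentiation replaced by an electronically fixed semisquarate, hydroxyl introduced last), setting out from 16 and 19: dimethyl squarate 16 is reduced with LiAlH(O-t-Bu)3 (THF, –78 °C) to 4-hydroxy-2,3-dimethoxycyclobut-2-en-1-one F1, which with catalytic HCl loses methanol to give 3-methoxycyclobut-3-ene-1,2-dione F2. In F2 only the carbonyl next to the methoxy-bearing carbon is a free ketone (the other is a vinylogous ester), so 19 should add there to give alkenylcyclobutenone F3. Heating in toluene should give methoxy hydroquinone F4, and Ag2O then 5-demethoxyubiquinone-6 F5. Weitz–Scheffer epoxidation (H2O2, Na2CO3, EtOH, 0 °C) of the unsubstituted methoxy-enone double bond should give quinone epoxide F6, and base-induced epoxide opening (Et3N or silica gel) moves the oxygen to the former CH carbon. The fallback comes back to the route at target 25.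

Step 9. Transmetalation may be slow at the hindered tin-bearing carbon, the product may be allylated a second time at tin, or the π-allyl intermediate may give the branched or E/Z-scrambled diene. Fallback (Wittig construction of the trisubstituted alkene instead of alkenyl–allyl coupling), setting out from 11: alkylation of Ph3P=CH2 with 11 gives homoallylic phosphonium bromide F7. NaHMDS gives ylide F8, iodine gives α-iodophosphonium iodide F9, a second equivalent of NaHMDS gives α-iodo ylide F10, and acetaldehyde (Stork–Zhao olefination) should give (2Z)-vinyl iodide F11. Iodine–lithium exchange with t-BuLi (2 equiv, –78 °C) proceeds with retention, and the fallback comes back to the route at alkenyllithium 19.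

Step 13. The methyl group cis to the ring on the alkene terminus may slow the 6π closure enough for a 1,7-hydrogen shift in the dienylketene, or lactonisation to a furanone, to compete and erode the conversion to 23. Fallback (ring expansion of an alkynyl instead of an alkenyl cyclobutenone, side chain attached afterwards), setting out from 18 and 11: prop-1-ynyllithium adds to 18 to give alkynylcyclobutenone F12. At 110 °C in toluene this should open to enynylketene F13 and close with hydrogen transfer (Moore rearrangement) to silyloxyquinone F14, whose only unsubstituted ring carbon is the one destined for the side chain. Bromide 11 and Bu3SnLi give hexaprenylstannane F15, and BF3·OEt2-promoted allylation of F14 with F15 (CH2Cl2, –78 °C; carbonyl addition then [3,3] shift) should deliver the hexaprenyl hydroquinone directly. The fallback comes back to the route at hydroquinone 23.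

Further compounds
F1 | step 12 | 4-hydroxy-2,3-dimethoxycyclobut-2-en-1-one | COC1=C(OC)C(=O)C1O
F2 | step 12 | 3-methoxycyclobut-3-ene-1,2-dione | COC1=CC(=O)C1=O
F3 | step 12 | 4-hydroxy-3-methoxy-4-[(2Z,5E,9E,13E,17E,21E)-6,10,14,18,22,26-hexamethylheptacosa-2,5,9,13,17,21,25-heptaen-3-yl]cyclobut-2-en-1-one | C/C=C(\C1(O)C(=O)C=C1OC)C/C=C(\C)CC/C=C(\C)CC/C=C(\C)CC/C=C(\C)CC/C=C(\C)CCC=C(C)C
F4 | step 12 | 2-methoxy-5-methyl-6-(all-E-hexaprenyl)benzene-1,4-diol | Cc1c(O)cc(OC)c(O)c1C/C=C(\C)CC/C=C(\C)CC/C=C(\C)CC/C=C(\C)CC/C=C(\C)CCC=C(C)C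
F5 | step 12 | 2-methoxy-5-methyl-6-(all-E-hexaprenyl)cyclohexa-2,5-diene-1,4-dione (5-demethoxyubiquinone-6) | COC1=CC(=O)C(C)=C(C/C=C(\C)CC/C=C(\C)CC/C=C(\C)CC/C=C(\C)CC/C=C(\C)CCC=C(C)C)C1=O
F6 | step 12 | 2,3-epoxy-2-methoxy-5-methyl-6-(all-E-hexaprenyl)cyclohex-5-ene-1,4-dione, racemic | COC12OC1C(=O)C(C)=C(C/C=C(\C)CC/C=C(\C)CC/C=C(\C)CC/C=C(\C)CC/C=C(\C)CCC=C(C)C)C2=O
F7 | step 9 | [(3E,7E,11E,15E,19E)-4,8,12,16,20,24-hexamethylpentacosa-3,7,11,15,19,23-hexaen-1-yl]triphenylphosphonium bromide | [Br-].c1ccccc1[P+](c1ccccc1)(c1ccccc1)CC/C=C(\C)CC/C=C(\C)CC/C=C(\C)CC/C=C(\C)CC/C=C(\C)CCC=C(C)C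
F8 | step 9 | [(3E,7E,11E,15E,19E)-4,8,12,16,20,24-hexamethylpentacosa-3,7,11,15,19,23-hexaen-1-ylidene]triphenylphosphorane | c1ccccc1P(c1ccccc1)(c1ccccc1)=CC/C=C(\C)CC/C=C(\C)CC/C=C(\C)CC/C=C(\C)CC/C=C(\C)CCC=C(C)C
F9 | step 9 | [(3E,7E,11E,15E,19E)-1-iodo-4,8,12,16,20,24-hexamethylpentacosa-3,7,11,15,19,23-hexaen-1-yl]triphenylphosphonium iodide | [I-].c1ccccc1[P+](c1ccccc1)(c1ccccc1)C(I)C/C=C(\C)CC/C=C(\C)CC/C=C(\C)CC/C=C(\C)CC/C=C(\C)CCC=C(C)C
F10 | step 9 | [(3E,7E,11E,15E,19E)-1-iodo-4,8,12,16,20,24-hexamethylpentacosa-3,7,11,15,19,23-hexaen-1-ylidene]triphenylphosphorane | c1ccccc1P(c1ccccc1)(c1ccccc1)=C(I)C/C=C(\C)CC/C=C(\C)CC/C=C(\C)CC/C=C(\C)CC/C=C(\C)CCC=C(C)C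
F11 | step 9 | (2Z,5E,9E,13E,17E,21E)-3-iodo-6,10,14,18,22,26-hexamethylheptacosa-2,5,9,13,17,21,25-heptaene | C/C=C(\I)C/C=C(\C)CC/C=C(\C)CC/C=C(\C)CC/C=C(\C)CC/C=C(\C)CCC=C(C)C
F12 | step 13 | 4-hydroxy-3-methoxy-4-(prop-1-yn-1-yl)-2-[(triisopropylsilyl)oxy]cyclobut-2-en-1-one, racemic | CC#CC1(O)C(=O)C(O[Si](C(C)C)(C(C)C)C(C)C)=C1OC
F13 | step 13 | (3Z)-4-hydroxy-3-methoxy-2-[(triisopropylsilyl)oxy]hepta-1,3-dien-5-yn-1-one (enynylketene) | O=C=C(O[Si](C(C)C)(C(C)C)C(C)C)/C(OC)=C(/O)C#CC
F14 | step 13 | 2-methoxy-5-methyl-3-[(triisopropylsilyl)oxy]cyclohexa-2,5-diene-1,4-dione | COC1=C(O[Si](C(C)C)(C(C)C)C(C)C)C(=O)C(C)=CC1=O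
F15 | step 13 | tributyl(all-E-hexaprenyl)stannane | CCCC[Sn](CCCC)(CCCC)C/C=C(\C)CC/C=C(\C)CC/C=C(\C)CC/C=C(\C)CC/C=C(\C)CCC=C(C)C
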